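The lactone ring (O1–C2–C3–C4–C5) is cut back to a cyclobutanone: C4, which carries the ring-B benzyl group, lies on the mirror plane of a 3-(arylmethyl)cyclobutanone, and O1 is inserted between C2 and C5. One catalytic Baeyer–Villiger oxidation therefore forms the five-membered ring and fixes C4 as R. Its substrate is eugenol-derived ring B carrying the cyclobutanone on the old allyl carbons and, ortho to the benzylated phenol, the future keto-alcohol arm locked as a cis-diaryl acetonide made by an auxiliary aldol. The trans C3 benzyl group, a separately made (2S,3R)-phenylcoumaran bromide, is then added by enolate alkylation; deprotection, benzylic oxidation and hydrogenolysis finish.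

Key step: step 11

Labels: lactone O1, C2 (carbonyl), C3, C4, C5 (OCH2); ring A is the 4-hydroxy-3-methoxyphenyl ketone ring, ring B the eugenol-derived ring.

Design remark: the ring-B phenol stays benzylated and the ketone stays masked as the acetonide-protected carbinol until the lactone is complete. A free ortho phenol would close onto the benzylic carbinol under acid, and a free ketone would make its alpha carbon enolisable under the alkylation base.

Assumption: which antipode of the N,N'-dioxide ligand delivers the R lactone is settled beforehand on plain 3-benzylcyclobutanone, whose lactone enantiomers are known compounds.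

Commercial inputs besides eugenol: 4-(benzyloxy)-3-methoxybenzaldehyde, 5-bromo-2-hydroxy-3-methoxybenzaldehyde, both antipodes of 4-benzyl-2-oxazolidinone, trichloroacetyl chloride.

**Part A: ring B, arm, cyclobutanone, lactone**

Step 1
Reactants: 1 eugenol
Product: 3 5-allyl-2-hydroxy-3-methoxybenzaldehyde, via salicyl alcohol 2 (not isolated)
Conditions: MgCl2, Et3N, (CH2O)n, MeCN, reflux; aq. HCl work-up
Reagents that add atoms: paraformaldehyde (formaldehyde unit), C=O
Why: Magnesium-phenoxide-directed ortho-formylation, in which chelated formaldehyde is delivered to the only free ortho position to give salicyl alcohol 2 and a second formaldehyde oxidises it by hydride transfer.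

Step 2
Reactants: 3 5-allyl-2-hydroxy-3-methoxybenzaldehyde
Product: 4 5-allyl-2-(benzyloxy)-3-methoxybenzaldehyde
Conditions: BnBr, K2CO3, DMF, rt
Reagents that add atoms: benzyl bromide, BrCc1ccccc1
Why: Williamson etherification of the phenoxide, benzyl being chosen because it should survive every later step and leave by neutral hydrogenolysis at the very end.

Step 3
Reactants: 4 5-allyl-2-(benzyloxy)-3-methoxybenzaldehyde
Product: 5 racemic 1-[5-allyl-2-(benzyloxy)-3-methoxyphenyl]-2,2,2-trichloroethan-1-ol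
Conditions: CHCl3 (solvent), DBU, rt
Reagents that add atoms: chloroform, ClC(Cl)Cl
Why: Amidine-promoted addition of the trichloromethyl anion to the aldehyde, the first half of a Jocic-type homologation, with no stereocontrol needed because the carbinol carbon becomes a CH2 group.

Step 4
Reactants: 5 racemic 1-[5-allyl-2-(benzyloxy)-3-methoxyphenyl]-2,2,2-trichloroethan-1-ol
Product: 8 [5-allyl-2-(benzyloxy)-3-methoxyphenyl]acetic acid, via dichlorooxirane 6 (not isolated), via acid chloride 7 (not isolated)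
Conditions: NaBH4, NaOH, t-BuOH, 40–55 °C; then aq. HCl to pH 2
Reagents that add atoms: sodium hydroxide, [Na+].[OH-]
Why: Jocic-type reductive homologation, in which the alkoxide closes to dichlorooxirane 6, hydride opens it at the benzylic carbon to give acid chloride 7 and hydroxide converts this into the carboxylate, under conditions too mild to isomerise the allyl group.

Step 5
Reactants: 8 [5-allyl-2-(benzyloxy)-3-methoxyphenyl]acetic acid, 9 (R)-4-benzyl-2-oxazolidinone
Product: 11 (R)-4-benzyl-3-{[5-allyl-2-(benzyloxy)-3-methoxyphenyl]acetyl}oxazolidin-2-one, via mixed pivalic anhydride 10 (not isolated)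
Conditions: t-BuCOCl, Et3N, THF, −20 °C; then 9, LiCl, −20 °C → rt
Reagents that add atoms: none
Why: N-acylation of the oxazolidinone through the mixed pivalic anhydride with LiCl activation, a standard auxiliary loading that needs no strong base.

Step 6
Reactants: 11 (R)-4-benzyl-3-{[5-allyl-2-(benzyloxy)-3-methoxyphenyl]acetyl}oxazolidin-2-one, 12 4-(benzyloxy)-3-methoxybenzaldehyde
Product: 14 (4R)-4-benzyl-3-{(2R,3R)-2-[5-allyl-2-(benzyloxy)-3-methoxyphenyl]-3-[4-(benzyloxy)-3-methoxyphenyl]-3-hydroxypropanoyl}oxazolidin-2-one, via Z-boron enolate 13 (not isolated)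
Conditions: Bu2BOTf, i-Pr2NEt, CH2Cl2, −78 → 0 °C; 12, −78 → 0 °C; pH 7 buffer, MeOH, 30% H2O2, 0 °C
Reagents that add atoms: none
Why: Evans syn-aldol, in which Z-boron enolate 13 reacts through a chair Zimmerman–Traxler transition state on the face away from the auxiliary benzyl group, setting the aryl-bearing carbon as 2R (the later S carbon next to the ketone) and the carbinol as 3R.

Step 7
Reactants: 14 syn-aldol imide
Product: 15 (1R,2S)-2-[5-allyl-2-(benzyloxy)-3-methoxyphenyl]-1-[4-(benzyloxy)-3-methoxyphenyl]propane-1,3-diol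
Conditions: LiBH4, THF–MeOH, 0 °C
Reagents that add atoms: none
Why: Reductive cleavage of the imide by LiBH4 should give the 1,3-diol and return the auxiliary without enolising the aryl-bearing stereocentre.

Step 8
Reactants: 15 (1R,2S)-diol
Product: 16 (4R,5S)-5-[5-allyl-2-(benzyloxy)-3-methoxyphenyl]-4-[4-(benzyloxy)-3-methoxyphenyl]-2,2-dimethyl-1,3-dioxane
Conditions: Me2C(OMe)2, PPTS (cat.), CH2Cl2, rt
Reagents that add atoms: 2,2-dimethoxypropane, COC(C)(C)OC
Why: Acetonide formation by transacetalisation, the syn diol giving the cis-4,5-diaryl dioxane whose axial C5 aryl group meets no syn-axial methyl, and the mask keeping the carbinol from ionising or oxidising later.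

Step 9
Reactants: 16 allyl acetonide, 17 trichloroacetyl chloride
Product: 18 2,2-dichloro-3-{4-(benzyloxy)-3-[(4R,5S)-4-[4-(benzyloxy)-3-methoxyphenyl]-2,2-dimethyl-1,3-dioxan-5-yl]-5-methoxybenzyl}cyclobutan-1-one (both configurations at the new ring carbon)
Conditions: Zn–Cu couple, POCl3, Et2O, rt, slow addition of 17
Reagents that add atoms: none
Why: Thermal [2+2] cycloaddition of dichloroketene, made from 17 and zinc, to the terminal alkene with the usual regiochemistry that puts the carbonyl carbon on the terminal CH2, POCl3 tying up ZnCl2 to spare the acetonide, and the uncontrolled new ring carbon losing its stereogenicity in step 10.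

Step 10
Reactants: 18 dichlorocyclobutanone
Product: 19 3-{4-(benzyloxy)-3-[(4R,5S)-4-[4-(benzyloxy)-3-methoxyphenyl]-2,2-dimethyl-1,3-dioxan-5-yl]-5-methoxybenzyl}cyclobutan-1-one
Conditions: Zn dust, NH4Cl, MeOH, rt
Reagents that add atoms: none
Why: Zinc reduction of the alpha,alpha-dichloroketone by two successive reductive dechlorinations under buffered, nearly neutral conditions that should leave the acetonide and benzyl ethers alone.

Step 11
Reactants: 19 3-(arylmethyl)cyclobutanone
Product: 21 (R)-4-{4-(benzyloxy)-3-[(4R,5S)-4-[4-(benzyloxy)-3-methoxyphenyl]-2,2-dimethyl-1,3-dioxan-5-yl]-5-methoxybenzyl}dihydrofuran-2(3H)-one, via Criegee adduct 20 (not isolated)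
Conditions: Sc(OTf)3 (10 mol %), C2-symmetric N,N'-dioxide ligand from pipecolic acid 2,6-diisopropylanilide with a propane-1,3-diyl bridge (12 mol %, antipode chosen to give (R)-lactone 21), dried mCPBA (1.2 equiv), EtOAc, −20 °C
Reagents that add atoms: mCPBA, OOC(=O)c1cccc(Cl)c1
Why: The scandium-bound ketone adds the peracid to give Criegee adduct 20, and a 1,2-shift of one of the two ring CH2 groups from carbon to oxygen, with loss of 3-chlorobenzoate, inserts O1 between C2 and C5. The closest known reaction type is the catalytic desymmetrising Baeyer–Villiger oxidation of prochiral 3-aryl- and 3-benzylcyclobutanones with chiral Lewis acid complexes and peracids. The five-membered lactone arises by ring expansion of the four-membered ketone, a migration and not a cyclisation, driven by release of ring strain. C4 is set by the catalyst alone, whose chiral pocket should hold the adduct so that only one enantiotopic C–C bond lies antiperiplanar to the O–O bond, while the arm stereocentres sit six bonds away and should neither help nor hinder. The step needs chemoselectivity for the ketone over the electron-rich arenes and benzyl ethers, which the strained and highly electrophilic cyclobutanone secures at −20 °C, and it needs the uncatalysed oxidation to stay slow, which low temperature and the ester solvent serve.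

**Part B: the (2S,3R)-phenylcoumaran bromide**

Step 12
Reactants: 22 5-bromo-2-hydroxy-3-methoxybenzaldehyde
Product: 23 5-bromo-3-methoxy-2-(methoxymethoxy)benzaldehyde
Conditions: MOMCl, i-Pr2NEt, CH2Cl2, 0 °C → rt
Reagents that add atoms: chloromethyl methyl ether, COCCl
Why: O-alkylation of the phenol to a MOM acetal, which should survive the basic homologation, the aldol and the hydride steps and later falls to the same acid that closes the coumaran.

Step 13
Reactants: 23 5-bromo-3-methoxy-2-(methoxymethoxy)benzaldehyde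
Product: 24 racemic 1-[5-bromo-3-methoxy-2-(methoxymethoxy)phenyl]-2,2,2-trichloroethan-1-ol
Conditions: CHCl3 (solvent), DBU, rt
Reagents that add atoms: chloroform, ClC(Cl)Cl
Why: Amidine-promoted trichloromethyl anion addition as in step 3, run without acid so that the MOM group is safe.

Step 14
Reactants: 24 racemic trichloromethyl carbinol
Product: 27 [5-bromo-3-methoxy-2-(methoxymethoxy)phenyl]acetic acid, via dichlorooxirane 25 (not isolated), via acid chloride 26 (not isolated)
Conditions: NaBH4, NaOH, t-BuOH, 40–55 °C; then citric acid to pH 4, 0 °C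
Reagents that add atoms: sodium hydroxide, [Na+].[OH-]
Why: Jocic-type reductive homologation as in step 4, to which the aryl bromide and the MOM acetal are inert, with a mild acidification that keeps the acetal.

Step 15
Reactants: 27 [5-bromo-3-methoxy-2-(methoxymethoxy)phenyl]acetic acid, 28 (S)-4-benzyl-2-oxazolidinone
Product: 30 (S)-4-benzyl-3-{[5-bromo-3-methoxy-2-(methoxymethoxy)phenyl]acetyl}oxazolidin-2-one, via mixed pivalic anhydride 29 (not isolated)
Conditions: t-BuCOCl, Et3N, THF, −20 °C; then 28, LiCl, −20 °C → rt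
Reagents that add atoms: none
Why: Mixed-anhydride N-acylation as in step 5, here with the antipodal auxiliary because the coumaran needs the opposite configuration at its aryl-bearing carbon.

Step 16
Reactants: 30 (S)-imide, 12 4-(benzyloxy)-3-methoxybenzaldehyde
Product: 32 (4S)-4-benzyl-3-{(2S,3S)-3-[4-(benzyloxy)-3-methoxyphenyl]-2-[5-bromo-3-methoxy-2-(methoxymethoxy)phenyl]-3-hydroxypropanoyl}oxazolidin-2-one, via Z-boron enolate 31 (not isolated)
Conditions: Bu2BOTf, i-Pr2NEt, CH2Cl2, −78 → 0 °C; 12, −78 → 0 °C; pH 7 buffer, MeOH, 30% H2O2, 0 °C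
Reagents that add atoms: none
Why: Evans syn-aldol through Z-boron enolate 31 and a chair Zimmerman–Traxler transition state, the S auxiliary setting the aryl-bearing carbon as 2S (the later C3 of the coumaran) and the carbinol as 3S.

Step 17
Reactants: 32 syn-aldol imide
Product: 33 (1S,2R)-1-[4-(benzyloxy)-3-methoxyphenyl]-2-[5-bromo-3-methoxy-2-(methoxymethoxy)phenyl]propane-1,3-diol
Conditions: LiBH4, THF–MeOH, 0 °C
Reagents that add atoms: none
Why: Reductive removal of the auxiliary by LiBH4 as in step 7, which should leave the aryl bromide and both stereocentres untouched.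

Step 18
Reactants: 33 (1S,2R)-diol
Product: 35 [(2S,3R)-2-[4-(benzyloxy)-3-methoxyphenyl]-5-bromo-7-methoxy-2,3-dihydro-1-benzofuran-3-yl]methanol, via phenol triol 34 (not isolated)
Conditions: HCl (1 M in MeOH), MeOH–CH2Cl2, 0 °C → rt
Reagents that add atoms: none
Why: Acid removes the MOM group to give phenol 34 and then ionises the para-benzyloxy benzylic carbinol to a stabilised cation that the ortho phenol captures in a reversible 5-exo SN1 ring closure, so that C2 is set under thermodynamic control as the trans (2S,3R) coumaran while C3 is untouched.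

Step 19
Reactants: 35 coumaran alcohol
Product: 36 {[(2S,3R)-2-[4-(benzyloxy)-3-methoxyphenyl]-5-bromo-7-methoxy-2,3-dihydro-1-benzofuran-3-yl]methoxy}(tert-butyl)dimethylsilane
Conditions: TBSCl, imidazole, DMF, rt
Reagents that add atoms: tert-butyldimethylsilyl chloride, CC(C)(C)[Si](C)(C)Cl
Why: Silylation of the only hydroxyl group, a primary TBS ether being chosen because the mild acid that opens the acetonide should remove it too.

Step 20
Reactants: 36 bromo coumaran silyl ether
Product: 39 [(2S,3R)-2-[4-(benzyloxy)-3-methoxyphenyl]-3-{[(tert-butyldimethylsilyl)oxy]methyl}-7-methoxy-2,3-dihydro-1-benzofuran-5-yl]methanol, via aryllithium 37 (not isolated), via aldehyde 38 (not isolated)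
Conditions: n-BuLi, THF, −78 °C; DMF, −78 → 0 °C; then MeOH, NaBH4, 0 °C
Reagents that add atoms: N,N-dimethylformamide, CN(C)C=O
Why: Bromine–lithium exchange, faster at −78 °C than any deprotonation of the coumaran, gives aryllithium 37, formylation with DMF releases aldehyde 38 on the methanol quench, and NaBH4 reduces it in the same flask.

Step 21
Reactants: 39 benzylic alcohol
Product: 40 {[(2S,3R)-2-[4-(benzyloxy)-3-methoxyphenyl]-5-(bromomethyl)-7-methoxy-2,3-dihydro-1-benzofuran-3-yl]methoxy}(tert-butyl)dimethylsilane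
Conditions: CBr4, PPh3, CH2Cl2, 0 °C; used at once
Reagents that add atoms: carbon tetrabromide, BrC(Br)(Br)Br
Why: Appel bromination of the primary benzylic alcohol under neutral conditions that should preserve the silyl ether and the acid-sensitive coumaran.

**Part C: union and endgame**

Step 22
Reactants: 21 (R)-lactone, 40 coumaran benzylic bromide
Product: 42 (3R,4R)-4-{4-(benzyloxy)-3-[(4R,5S)-4-[4-(benzyloxy)-3-methoxyphenyl]-2,2-dimethyl-1,3-dioxan-5-yl]-5-methoxybenzyl}-3-{[(2S,3R)-2-[4-(benzyloxy)-3-methoxyphenyl]-3-{[(tert-butyldimethylsilyl)oxy]methyl}-7-methoxy-2,3-dihydro-1-benzofuran-5-yl]methyl}dihydrofuran-2(3H)-one, via lithium enolate 41 (not isolated)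
Conditions: LiN(SiMe3)2, THF, −78 °C; then 40, DMPU, −78 → −40 °C
Reagents that add atoms: none
Why: Alkylation of lithium enolate 41 with the reactive benzylic bromide, the C4 substituent shielding one face of the planar enolate so that the electrophile enters anti to it and sets C3 as R in the trans lactone, the established outcome for beta-benzyl butyrolactones.

Step 23
Reactants: 42 alkylated lactone
Product: 43 (3R,4R)-4-{4-(benzyloxy)-3-[(1R,2S)-1-[4-(benzyloxy)-3-methoxyphenyl]-1,3-dihydroxypropan-2-yl]-5-methoxybenzyl}-3-{[(2S,3R)-2-[4-(benzyloxy)-3-methoxyphenyl]-3-(hydroxymethyl)-7-methoxy-2,3-dihydro-1-benzofuran-5-yl]methyl}dihydrofuran-2(3H)-one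
Conditions: AcOH–THF–H2O (3:1:1), 45 °C
Reagents that add atoms: none
Why: Mild aqueous acid should hydrolyse the acetonide and the primary silyl ether in one operation while being too weak to ionise the benzylic carbinol or the coumaran C2–O bond.

Step 24
Reactants: 43 triol
Product: 44 (3R,4R)-4-{4-(benzyloxy)-3-[(2S)-1-[4-(benzyloxy)-3-methoxyphenyl]-3-hydroxy-1-oxopropan-2-yl]-5-methoxybenzyl}-3-{[(2S,3R)-2-[4-(benzyloxy)-3-methoxyphenyl]-3-(hydroxymethyl)-7-methoxy-2,3-dihydro-1-benzofuran-5-yl]methyl}dihydrofuran-2(3H)-one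
Conditions: activated MnO2 (excess), CH2Cl2, rt
Reagents that add atoms: none
Why: Chemoselective oxidation of the single benzylic alcohol by activated MnO2, which should not touch the two saturated primary alcohols and, being neutral, should not epimerise the newly enolisable carbon between the ketone and ring B.

Step 25
Reactants: 44 tris(benzyl ether) keto diol
Product: 45 CNP0111438.1, (3R,4R)-3-{[(2S,3R)-3-(hydroxymethyl)-2-(4-hydroxy-3-methoxyphenyl)-7-methoxy-2,3-dihydro-1-benzofuran-5-yl]methyl}-4-{4-hydroxy-3-[(2S)-3-hydroxy-1-(4-hydroxy-3-methoxyphenyl)-1-oxopropan-2-yl]-5-methoxybenzyl}dihydrofuran-2(3H)-one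
Conditions: H2 (1 atm), 10% Pd/C, EtOAc, rt, stopped at full debenzylation
Reagents that add atoms: none
Why: Hydrogenolysis of the three aryl benzyl ethers on Pd/C, which should be faster than reduction of the electron-rich aryl ketone or opening of the coumaran C2–O bond, in a neutral medium that preserves the labile stereocentre alpha to the ketone.

**Compound list**

1 | eugenol | COc1cc(CC=C)ccc1O | starting material
2 | salicyl alcohol, 4-allyl-2-(hydroxymethyl)-6-methoxyphenol (not isolated) | COc1cc(CC=C)cc(CO)c1O | intermediate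
3 | 5-allyl-2-hydroxy-3-methoxybenzaldehyde | COc1cc(CC=C)cc(C=O)c1O | intermediate
4 | 5-allyl-2-(benzyloxy)-3-methoxybenzaldehyde | COc1cc(CC=C)cc(C=O)c1OCc1ccccc1 | intermediate
5 | racemic 1-[5-allyl-2-(benzyloxy)-3-methoxyphenyl]-2,2,2-trichloroethan-1-ol | COc1cc(CC=C)cc(C(O)C(Cl)(Cl)Cl)c1OCc1ccccc1 | intermediate
6 | dichlorooxirane, 3-[5-allyl-2-(benzyloxy)-3-methoxyphenyl]-2,2-dichlorooxirane (not isolated) | COc1cc(CC=C)cc(C2OC2(Cl)Cl)c1OCc1ccccc1 | intermediate
7 | acid chloride, [5-allyl-2-(benzyloxy)-3-methoxyphenyl]acetyl chloride (not isolated) | COc1cc(CC=C)cc(CC(Cl)=O)c1OCc1ccccc1 | intermediate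
8 | [5-allyl-2-(benzyloxy)-3-methoxyphenyl]acetic acid | COc1cc(CC=C)cc(CC(O)=O)c1OCc1ccccc1 | intermediate
9 | (R)-4-benzyl-2-oxazolidinone | O=C1N[C@H](Cc2ccccc2)CO1 | starting material
10 | mixed pivalic anhydride of 8 (not isolated) | COc1cc(CC=C)cc(CC(=O)OC(=O)C(C)(C)C)c1OCc1ccccc1 | intermediate
11 | (R)-4-benzyl-3-{[5-allyl-2-(benzyloxy)-3-methoxyphenyl]acetyl}oxazolidin-2-one | COc1cc(CC=C)cc(CC(=O)N2[C@H](Cc3ccccc3)COC2=O)c1OCc1ccccc1 | intermediate
12 | 4-(benzyloxy)-3-methoxybenzaldehyde | O=Cc1ccc(OCc2ccccc2)c(OC)c1 | starting material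
13 | Z-dibutylboron enolate of 11 (not isolated) | CCCCB(CCCC)O/C(=C\c1cc(CC=C)cc(OC)c1OCc1ccccc1)N1[C@H](Cc2ccccc2)COC1=O | intermediate
14 | (4R)-4-benzyl-3-{(2R,3R)-2-[5-allyl-2-(benzyloxy)-3-methoxyphenyl]-3-[4-(benzyloxy)-3-methoxyphenyl]-3-hydroxypropanoyl}oxazolidin-2-one | COc1cc(CC=C)cc([C@@H](C(=O)N2[C@H](Cc3ccccc3)COC2=O)[C@@H](O)c2ccc(OCc3ccccc3)c(OC)c2)c1OCc1ccccc1 | intermediate
15 | (1R,2S)-2-[5-allyl-2-(benzyloxy)-3-methoxyphenyl]-1-[4-(benzyloxy)-3-methoxyphenyl]propane-1,3-diol | COc1cc(CC=C)cc([C@@H](CO)[C@@H](O)c2ccc(OCc3ccccc3)c(OC)c2)c1OCc1ccccc1 | intermediate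
16 | (4R,5S)-5-[5-allyl-2-(benzyloxy)-3-methoxyphenyl]-4-[4-(benzyloxy)-3-methoxyphenyl]-2,2-dimethyl-1,3-dioxane | COc1cc(CC=C)cc([C@H]2COC(C)(C)O[C@H]2c2ccc(OCc3ccccc3)c(OC)c2)c1OCc1ccccc1 | intermediate
17 | trichloroacetyl chloride | ClC(Cl)(Cl)C(Cl)=O | starting material
18 | 2,2-dichloro-3-(arylmethyl)cyclobutanone carrying the acetonide arm (epimers at the ring CH) | COc1cc(CC2CC(=O)C2(Cl)Cl)cc([C@H]2COC(C)(C)O[C@H]2c2ccc(OCc3ccccc3)c(OC)c2)c1OCc1ccccc1 | intermediate
19 | 3-{4-(benzyloxy)-3-[(4R,5S)-4-[4-(benzyloxy)-3-methoxyphenyl]-2,2-dimethyl-1,3-dioxan-5-yl]-5-methoxybenzyl}cyclobutan-1-one | O=C1CC(Cc2cc(OC)c(OCc3ccccc3)c(c2)[C@H]4COC(C)(C)O[C@H]4c5ccc(OCc6ccccc6)c(OC)c5)C1 | intermediate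
20 | Criegee adduct of 19 with mCPBA (not isolated) | OC1(OOC(=O)c2cccc(Cl)c2)CC(Cc2cc(OC)c(OCc3ccccc3)c(c2)[C@H]2COC(C)(C)O[C@H]2c2ccc(OCc3ccccc3)c(OC)c2)C1 | intermediate
21 | (R)-4-{4-(benzyloxy)-3-[(4R,5S)-4-[4-(benzyloxy)-3-methoxyphenyl]-2,2-dimethyl-1,3-dioxan-5-yl]-5-methoxybenzyl}dihydrofuran-2(3H)-one | O=C1C[C@@H](Cc2cc(OC)c(OCc3ccccc3)c(c2)[C@H]4COC(C)(C)O[C@H]4c5ccc(OCc6ccccc6)c(OC)c5)CO1 | intermediate
22 | 5-bromo-2-hydroxy-3-methoxybenzaldehyde | COc1cc(Br)cc(C=O)c1O | starting material
23 | 5-bromo-3-methoxy-2-(methoxymethoxy)benzaldehyde | COCOc1c(OC)cc(Br)cc1C=O | intermediate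
24 | racemic 1-[5-bromo-3-methoxy-2-(methoxymethoxy)phenyl]-2,2,2-trichloroethan-1-ol | COCOc1c(OC)cc(Br)cc1C(O)C(Cl)(Cl)Cl | intermediate
25 | dichlorooxirane, 3-[5-bromo-3-methoxy-2-(methoxymethoxy)phenyl]-2,2-dichlorooxirane (not isolated) | COCOc1c(OC)cc(Br)cc1C1OC1(Cl)Cl | intermediate
26 | acid chloride, [5-bromo-3-methoxy-2-(methoxymethoxy)phenyl]acetyl chloride (not isolated) | COCOc1c(OC)cc(Br)cc1CC(Cl)=O | intermediate
27 | [5-bromo-3-methoxy-2-(methoxymethoxy)phenyl]acetic acid | COCOc1c(OC)cc(Br)cc1CC(O)=O | intermediate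
28 | (S)-4-benzyl-2-oxazolidinone | O=C1N[C@@H](Cc2ccccc2)CO1 | starting material
29 | mixed pivalic anhydride of 27 (not isolated) | COCOc1c(OC)cc(Br)cc1CC(=O)OC(=O)C(C)(C)C | intermediate
30 | (S)-4-benzyl-3-{[5-bromo-3-methoxy-2-(methoxymethoxy)phenyl]acetyl}oxazolidin-2-one | COCOc1c(OC)cc(Br)cc1CC(=O)N1[C@@H](Cc2ccccc2)COC1=O | intermediate
31 | Z-dibutylboron enolate of 30 (not isolated) | CCCCB(CCCC)O/C(=C\c1cc(Br)cc(OC)c1OCOC)N1[C@@H](Cc2ccccc2)COC1=O | intermediate
32 | (4S)-4-benzyl-3-{(2S,3S)-3-[4-(benzyloxy)-3-methoxyphenyl]-2-[5-bromo-3-methoxy-2-(methoxymethoxy)phenyl]-3-hydroxypropanoyl}oxazolidin-2-one | COCOc1c(OC)cc(Br)cc1[C@H](C(=O)N1[C@@H](Cc2ccccc2)COC1=O)[C@H](O)c1ccc(OCc2ccccc2)c(OC)c1 | intermediate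
33 | (1S,2R)-1-[4-(benzyloxy)-3-methoxyphenyl]-2-[5-bromo-3-methoxy-2-(methoxymethoxy)phenyl]propane-1,3-diol | COCOc1c(OC)cc(Br)cc1[C@H](CO)[C@H](O)c1ccc(OCc2ccccc2)c(OC)c1 | intermediate
34 | phenol triol, (1S,2R)-1-[4-(benzyloxy)-3-methoxyphenyl]-2-(5-bromo-2-hydroxy-3-methoxyphenyl)propane-1,3-diol (not isolated) | COc1cc(Br)cc([C@H](CO)[C@H](O)c2ccc(OCc3ccccc3)c(OC)c2)c1O | intermediate
35 | [(2S,3R)-2-[4-(benzyloxy)-3-methoxyphenyl]-5-bromo-7-methoxy-2,3-dihydro-1-benzofuran-3-yl]methanol | Brc1cc(OC)c2c(c1)[C@H](CO)[C@@H](c1ccc(OCc3ccccc3)c(OC)c1)O2 | intermediate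
36 | TBS ether of 35 | Brc1cc(OC)c2c(c1)[C@H](CO[Si](C)(C)C(C)(C)C)[C@@H](c1ccc(OCc3ccccc3)c(OC)c1)O2 | intermediate
37 | aryllithium from 36 (not isolated) | [Li]c1cc(OC)c2c(c1)[C@H](CO[Si](C)(C)C(C)(C)C)[C@@H](c1ccc(OCc3ccccc3)c(OC)c1)O2 | intermediate
38 | (2S,3R)-2-[4-(benzyloxy)-3-methoxyphenyl]-3-{[(tert-butyldimethylsilyl)oxy]methyl}-7-methoxy-2,3-dihydro-1-benzofuran-5-carbaldehyde (not isolated) | O=Cc1cc(OC)c2c(c1)[C@H](CO[Si](C)(C)C(C)(C)C)[C@@H](c1ccc(OCc3ccccc3)c(OC)c1)O2 | intermediate
39 | [(2S,3R)-2-[4-(benzyloxy)-3-methoxyphenyl]-3-{[(tert-butyldimethylsilyl)oxy]methyl}-7-methoxy-2,3-dihydro-1-benzofuran-5-yl]methanol | OCc1cc(OC)c2c(c1)[C@H](CO[Si](C)(C)C(C)(C)C)[C@@H](c1ccc(OCc3ccccc3)c(OC)c1)O2 | intermediate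
40 | {[(2S,3R)-2-[4-(benzyloxy)-3-methoxyphenyl]-5-(bromomethyl)-7-methoxy-2,3-dihydro-1-benzofuran-3-yl]methoxy}(tert-butyl)dimethylsilane | BrCc1cc(OC)c2c(c1)[C@H](CO[Si](C)(C)C(C)(C)C)[C@@H](c1ccc(OCc3ccccc3)c(OC)c1)O2 | intermediate
41 | lithium enolate of 21 (not isolated) | [Li]OC1=C[C@@H](Cc2cc(OC)c(OCc3ccccc3)c(c2)[C@H]2COC(C)(C)O[C@H]2c2ccc(OCc3ccccc3)c(OC)c2)CO1 | intermediate
42 | (3R,4R)-trans-dibenzyl lactone with acetonide arm, three benzyl ethers and TBS ether | O=C1OC[C@H](Cc2cc(OC)c(OCc3ccccc3)c(c2)[C@H]2COC(C)(C)O[C@H]2c2ccc(OCc3ccccc3)c(OC)c2)[C@H]1Cc1cc(OC)c2c(c1)[C@H](CO[Si](C)(C)C(C)(C)C)[C@@H](c1ccc(OCc3ccccc3)c(OC)c1)O2 | intermediate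
43 | (3R,4R)-lactone triol with (1R,2S)-1,3-dihydroxypropan-2-yl arm and three benzyl ethers | O=C1OC[C@H](Cc2cc(OC)c(OCc3ccccc3)c(c2)[C@@H](CO)[C@@H](O)c2ccc(OCc3ccccc3)c(OC)c2)[C@H]1Cc1cc(OC)c2c(c1)[C@H](CO)[C@@H](c1ccc(OCc3ccccc3)c(OC)c1)O2 | intermediate
44 | (3R,4R)-lactone keto diol with (2S)-3-hydroxy-1-oxopropan-2-yl arm and three benzyl ethers | O=C1OC[C@H](Cc2cc(OC)c(OCc3ccccc3)c(c2)[C@@H](CO)C(=O)c2ccc(OCc3ccccc3)c(OC)c2)[C@H]1Cc1cc(OC)c2c(c1)[C@H](CO)[C@@H](c1ccc(OCc3ccccc3)c(OC)c1)O2 | intermediate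
45 | CNP0111438.1 | COc1cc(C(=O)[C@H](CO)c2cc(C[C@H]3COC(=O)[C@@H]3Cc3cc(OC)c4c(c3)[C@H](CO)[C@@H](c3ccc(O)c(OC)c3)O4)cc(OC)c2O)ccc1O | target

**Step count and risks**

Total step count: 25 (steps 1–11 main line, steps 12–21 bromide branch, steps 22–25 union and endgame).
Longest linear sequence: 15 steps (steps 1–11, then 22–25).

Three steps most likely to fail:

1. Step 11. The catalyst may discriminate poorly between the two enantiotopic methylene groups, the uncatalysed peracid pathway may erode selectivity, or the many ether oxygens may bind scandium. The result would be a mixture of C4 epimers that cannot be separated this far from the arm stereocentres. Fallback: abandon ring expansion and make the same lactone by enantioselective carbenoid C–H insertion. Setting out from allyl acetonide 16, hydroboration–oxidation (9-BBN, then NaOH/H2O2) should give the 3-arylpropan-1-ol F1. Acylation with glyoxylic acid chloride tosylhydrazone followed by Et3N should give the diazoacetate F2. The chiral dirhodium carboxamidate Rh2(4R-MPPIM)4, or its antipode if the sense requires, in refluxing CH2Cl2 should insert the carbenoid into the C–H bond beta to the ester oxygen and give lactone 21, where the route is rejoined.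

2. Step 9. Zinc salts and the acid chloride may open or acylate the benzylic acetonide, and the unactivated terminal alkene may be consumed slowly while the ketene oligomerises. Fallback: a keteniminium [2+2] cycloaddition with no zinc and no chlorine. Setting out from 16, N,N-dimethylacetamide, Tf2O and 2,4,6-collidine in refluxing 1,2-dichloroethane should give the cyclobutaniminium triflate F3, which aqueous NaHCO3 hydrolyses to cyclobutanone 19; step 10 then falls away.

3. Step 24. The heterogeneous oxidation of a hindered secondary carbinol may stall, and forcing it may lead to retro-aldol loss of formaldehyde or dehydration of the beta-hydroxy ketone on the oxide surface. Fallback: make the benzylic alcohol the only free hydroxyl and use a homogeneous oxidant. Setting out from triol 43, TBSCl and imidazole at 0 °C should silylate the two primary alcohols to give the bis-silyl ether F4. Dess–Martin periodinane buffered with NaHCO3 should then give the bis-silyl ketone F5, and HF·pyridine in THF–pyridine at 0 °C should remove both silyl groups without base to give keto diol 44.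

**Further compounds**

F1 | step 11 | 3-{4-(benzyloxy)-3-[(4R,5S)-4-[4-(benzyloxy)-3-methoxyphenyl]-2,2-dimethyl-1,3-dioxan-5-yl]-5-methoxyphenyl}propan-1-ol | OCCCc1cc(OC)c(OCc2ccccc2)c(c1)[C@H]1COC(C)(C)O[C@H]1c1ccc(OCc2ccccc2)c(OC)c1
F2 | step 11 | diazoacetate of F1 | [N-]=[N+]=CC(=O)OCCCc1cc(OC)c(OCc2ccccc2)c(c1)[C@H]1COC(C)(C)O[C@H]1c1ccc(OCc2ccccc2)c(OC)c1
F3 | step 9 | N,N-dimethylcyclobutaniminium triflate corresponding to 19 | C[N+](C)=C1CC(Cc2cc(OC)c(OCc3ccccc3)c(c2)[C@H]2COC(C)(C)O[C@H]2c2ccc(OCc3ccccc3)c(OC)c2)C1.[O-]S(=O)(=O)C(F)(F)F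
F4 | step 24 | bis(TBS) ether of 43 at both primary alcohols, benzylic carbinol free | O=C1OC[C@H](Cc2cc(OC)c(OCc3ccccc3)c(c2)[C@@H](CO[Si](C)(C)C(C)(C)C)[C@@H](O)c2ccc(OCc3ccccc3)c(OC)c2)[C@H]1Cc1cc(OC)c2c(c1)[C@H](CO[Si](C)(C)C(C)(C)C)[C@@H](c1ccc(OCc3ccccc3)c(OC)c1)O2
F5 | step 24 | bis(TBS) ether of 44 | O=C1OC[C@H](Cc2cc(OC)c(OCc3ccccc3)c(c2)[C@@H](CO[Si](C)(C)C(C)(C)C)C(=O)c2ccc(OCc3ccccc3)c(OC)c2)[C@H]1Cc1cc(OC)c2c(c1)[C@H](CO[Si](C)(C)C(C)(C)C)[C@@H](c1ccc(OCc3ccccc3)c(OC)c1)O2
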